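The trap in this flask is to read 1.20 equivalents of L to D as an excess, when the steps spend two L on each Z: one in Q + L → X and one in L + J → G, before X + G → Z.

- north-east: D 5 mM; L 12 mM (in portions, 2); E 0.73 mM (held); run made earlier; portions every 2.0 s
- flask: D 10 mM; L 12.0 mM (in portions, 2); E 0.73 mM (held); time 40 min; the portions of L follow each other after 2.0 s, the first at the start

north-east run (percent of the D charged)

| time / min | D / % | Z / % |
|---|---|---|
| 2.00 | 78 | 24 |
| 4.00 | 49 | 47 |
| 6.00 | 28 | 72 |
| 8.00 | 8 | 89 |

(readings scatter by 2 percentage points)

- D is a solid; its amount is given per volume of the solution
- at the start none of J is dissolved
- the numbers in the tables scatter by 2 percentage points (one standard deviation)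
- steps under discussion: X + G -> Z; E <-> J; Q + L -> X; L + J -> G; D <-> Q
- at the start none of D is in solution
- what has only dissolved of D counts as not reacted
- the reaction counts as stopped when no species that holds the D changes by six tenths of a point or more over the second half of the time

- why nothing more happens at 40 min, or that something still does (for what has run out or reacted, a solid counts together with what of it has only dissolved) (all of D has reacted / L has run out first / it is still moving)
- part of the D that has turned into other species by 40 min (what has only dissolved does not count)
- amount of Z at 40 min, in percent of the D charged

So this flask's charge pays for 60.0% of the D as Z. This share, the L charge over twice the D charge, is what I carry: the L ceiling. L is the limiting reagent in this flask because the 6.00 mM of Z it pays for is less than the 10 mM of D. In the north-east run the ceiling stood at 120%, above the D charged, so that run shows me a pace and no stop.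

In the first instants of this flask both portions of L are in after 2.0 s, far sooner than the first reading at 2.00 min, while D passes into solution as Q and E as J. For the middle I take the pace from the north-east run, where D and Z sum to 97.0% at 8.00 min, so the readings show no pile-up of X there, and Z gains a read 0.542 mM/min. If that pace, read at a different D charge, carries over, I estimate that this flask spends its 12.0 mM of L in about 11.1 min, well before 40 min. For the end I expect conversion and Z together just under the ceiling, with about 40.0% of the D still there as D or Q.

The forecast says L has run out first, with conversion 56% and Z 55%. Its ground is that “12 mM L can make at most 6 mM Z”, and its figure lies lower than my "just under the ceiling".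

The flask gives L has run out first, with conversion 58.2% and Z 58.2%.

    X + G → Z (k = 130 /M/s)
    E ⇌ J, rate k2*(csat - [J]) (kL = 0.630 /s)
    Q + L → X (k = 31.0 /M/s)
    L + J → G (k = 2.90 /M/s)
    D ⇌ Q, rate k5*(cs5 - [Q]) while solid is left; crystals form when [Q] > cs5 (solubility = 0.580 mM, k = 0.0190 /s)

The forecast stands. In this flask L is at 0% at 40.0 min, with X at 0% and G at 0.351 mM, and the gap of 1.8 percentage points below the ceiling matches that G counted as L not paid into Z, 1.8 points. With the other amounts and the time held, Z moves 5 points from this flask's value at L 10.8 mM or 13.7 mM, or at D 9.21 mM or 10.9 mM. The neighbour with 17 mM of D has a ceiling of 35.3%, and its 0.351 mM of G takes off 1 point, which leaves 34.3%; that flask stands at L 0% and Z 34.3%.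

The runs are calculated with made-up constants; the scatter is artificial.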